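Time is the first setting. By hand, more time means more turnover, and the teal run shows the share of target in target plus side product (the selectivity) going from 65.5% at 3.00 h to 54.8% at 20.0 h. Target minus side product, though, reads 7.2 percentage points at both times. Call the mean of that difference over the teal run, in percent of the starting material charged, the gap: 6.2 points, a reading from values that each carry a standard deviation of 1 point. With X as target plus side product, algebra gives:

share = 0.5 + gap / (2 X)

The charge is the second setting. The violet gap, 8.8 points, is larger than teal's. As concentrations, teal over violet reads 1.41, near the root of the charge ratio, 1.41.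

| flask | starting material | coupling partner | remark | time |
|---|---|---|---|---|
| teal | 0.017 M | 1 equiv | run made earlier |  |
| violet | 0.0085 M | 1 equiv | run made earlier |  |
| red | 0.013 M | 1 equiv | run made earlier |  |
| noon | 0.017 M | 1.00 equiv | a tube with plug flow, the mixed feed as stated, residence time 20 h | 20 h |
| autumn | 0.017 M | 1.00 equiv | a closed flask charged with all of it at once and left for 20 h | 20 h |
| winter | 0.017 M | 1.00 equiv | a single well-mixed tank run continuously and read at steady state, 20 h in it on average |  |
| dawn | 0.017 M (fed, over 16.0 h) | 1.00 equiv | all but starting material at the start; starting material goes in evenly over 16.0 h, the run ends at 20 h | 20 h |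

| run | time / h | target / % | side product / % |
|---|---|---|---|
| teal | 3.00 | 15.2 | 8.0 |
| teal | 6.00 | 24.0 | 17.6 |
| teal | 8.00 | 28.6 | 21.0 |
| teal | 12.0 | 30.8 | 26.7 |
| teal | 15.0 | 36.9 | 32.3 |
| teal | 20.0 | 41.3 | 34.1 |
| violet | 3.00 | 14.7 | 6.0 |
| violet | 6.00 | 20.6 | 11.9 |
| violet | 8.00 | 23.1 | 12.6 |
| violet | 12.0 | 28.5 | 19.8 |
| violet | 15.0 | 32.6 | 23.1 |
| violet | 20.0 | 36.0 | 29.6 |
| red | 1.50 | 9.0 | 3.7 |
| red | 2.50 | 13.2 | 5.1 |
| red | 4.00 | 15.8 | 9.9 |
| red | 6.00 | 20.7 | 15.4 |
| red | 8.00 | 26.5 | 18.2 |
| red | 12.0 | 31.7 | 23.4 |
| red | 20.0 | 40.6 | 34.0 |

(standard deviation of a reading: 1 percentage point)

- the stated concentrations are those of everything mixed, before any reaction; amounts are the same in each set-up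
- the earlier runs were read with a standard deviation of 1 percentage point
- the feed brings no volume worth counting
- the earlier runs were made in a closed, stirred flask

- the set-up with the highest share of target in all that became target or side product, at the outlet or at the end ("none" if the first two lie within 2 percentage points) (noon / autumn / winter / dawn / none)
- share of target in all that became target or side product, at the outlet or at the end, noon
- share of target in all that became target or side product, at the outlet or at the end, autumn
- share of target in all that became target or side product, at the outlet or at the end, winter
- share of target in all that became target or side product, at the outlet or at the end, dawn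

The vessel is the third setting. Noon's plug flow repeats autumn's closed flask slice by slice. Winter and dawn should turn over less, and my reckoning holds the teal gap and takes first-order loss from teal:

k = 0.0701 /h

autumn and noon: X = 75.4%, share 54.1%

winter: X = 58.4%, share 55.3%

dawn: X = 54.6%, share 55.7%

In this reckoning dawn comes highest, but 0.40 points over winter lies under the margin of 2 points, so my answer is none.

The forecast parts from this: noon 55%, autumn 55%, winter 51.5%, dawn 60%, best dawn: “Dawn is best, though less certain.”

The simulation gives noon 53.8%, autumn 53.8%, winter 54.7%, dawn 55.4%, best none.

    starting material ⇌ intermediate + leaving ligand (K = 5.10 × 10⁻⁶ M, k = 1.11 × 10⁻⁴ /s)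
    coupling partner + intermediate → target (k = 0.201 /M/s)
    starting material + leaving ligand → side product (k = 0.00926 /M/s)

In autumn at 20.0 h the leaving ligand is made at 0.953 of the rate at which it is used up, each step taken net. By the equations, c(leaving ligand) equals c(target) minus c(side product) plus c(intermediate), and in autumn at that time it stands at 0.00102 M. Dawn's turnover at 20.0 h with the teal gap gives 55.3%. For the neighbour of autumn charged with 0.0068 M, the violet gap scaled by the root of the charge ratio and that flask's turnover at the end give 57.8%; the neighbour stands at 57.8%.

The numbers in the tables were generated by integration for substances that don't exist.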